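**Plan**

- Feature: numbering the ring as a benzoic acid (CO2H on C-1, OH on C-2, OMe on C-4, side chain on C-6, chain carbons primed), the oxygenated ring is the dehydrogenated form of a 2,4-dioxocyclohexane-1-carboxylate. In that form C-6 is a saturated carbon, so an enone β-carbon can bring it in together with the chain.
- Cuts: the arene is taken back to the cyclohexenone, then C-2–C-3 (Dieckmann) and C-1–C-6 (Michael) are cut to give dimethyl malonate and an E-enone. The enone is cut at C-5–C-6 (Wittig) and at C-1'–C-2' (acylation of Meldrum's acid), leading back to 12-hydroxydodecanoic acid.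
- Forward: the chain is built first (silyl ether, β-keto ester, dioxolane, aldehyde, enone). The only carbocycle closes in step 6, followed by brominative aromatisation, hydrodebromination, 4-O-methylation, saponification and acidic unmasking.
- Stereochemistry: the target has no stereocentre. C-1 and C-6 of the cyclohexenone form as a racemic trans pair and vanish on aromatisation; the E-alkene comes from the stabilised ylide.

Key step: step 6

Remark: TBS = tert-butyldimethylsilyl; the side chain is read as 13-hydroxy-2-oxotridecyl (eleven methylenes between the ketone and the carbinol carbon).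

**Route**

Step 1
Reactants: 1 12-hydroxydodecanoic acid
Product: 3 12-[(tert-butyldimethylsilyl)oxy]dodecanoic acid, via bis-silylated ester 2 (not isolated)
Conditions: TBSCl (2.4 equiv), imidazole (5 equiv), DMF, rt; then K2CO3, MeOH/THF/H2O, rt; 1 M HCl to pH 4, 0 °C
Reagents that add atoms: tert-butyldimethylsilyl chloride, CC(C)(C)[Si](C)(C)Cl
Why: Imidazole-promoted silylation (Corey conditions) covers both the hydroxyl and the carboxyl group, and the much more labile silyl ester is then cleaved selectively by carbonate in aqueous methanol, leaving the primary silyl ether.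

Step 2
Reactants: 3 12-[(tert-butyldimethylsilyl)oxy]dodecanoic acid; 4 Meldrum's acid
Product: 6 methyl 14-[(tert-butyldimethylsilyl)oxy]-3-oxotetradecanoate, via acyl Meldrum's acid 5 (not isolated)
Conditions: DCC, DMAP, CH2Cl2, 0 °C to rt; filter; then MeOH (5 equiv), toluene, 85 °C
Reagents that add atoms: methanol, CO
Why: Carbodiimide-mediated C-acylation of Meldrum's acid, then thermal loss of acetone and CO2 through an acylketene that methanol traps (Oikawa–Yonemitsu β-keto ester synthesis), adds C-1' and the future C-6 carbon under conditions a primary silyl ether tolerates.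

Step 3
Reactants: 6 methyl 14-[(tert-butyldimethylsilyl)oxy]-3-oxotetradecanoate
Product: 7 methyl 2-(2-{11-[(tert-butyldimethylsilyl)oxy]undecyl}-1,3-dioxolan-2-yl)acetate
Conditions: (Me3SiOCH2)2 (2 equiv), Me3SiOTf (0.05 equiv), CH2Cl2, −78 to −20 °C; pyridine quench
Reagents that add atoms: 1,2-bis(trimethylsilyloxy)ethane, C[Si](C)(C)OCCO[Si](C)(C)C
Why: Noyori ketalisation (silylated diol, catalytic silyl triflate, low temperature) masks the ketone without the protic acid and free alcohol that would endanger the silyl ether, so that the later enone carries no second enolisable carbonyl.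

Step 4
Reactants: 7 methyl 2-(2-{11-[(tert-butyldimethylsilyl)oxy]undecyl}-1,3-dioxolan-2-yl)acetate
Product: 8 2-(2-{11-[(tert-butyldimethylsilyl)oxy]undecyl}-1,3-dioxolan-2-yl)acetaldehyde
Conditions: iBu2AlH (1.1 equiv), CH2Cl2, −78 °C; MeOH, then aq. KNaC4H4O6 (potassium sodium tartrate); used crude
Reagents that add atoms: none
Why: Partial ester reduction with iBu2AlH at −78 °C should stop at the aldehyde because the tetrahedral aluminium hemiacetal, chelated by a dioxolane oxygen, does not collapse before the quench.

Step 5
Reactants: 8 2-(2-{11-[(tert-butyldimethylsilyl)oxy]undecyl}-1,3-dioxolan-2-yl)acetaldehyde; 9 1-(triphenylphosphoranylidene)propan-2-one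
Product: 10 (E)-5-(2-{11-[(tert-butyldimethylsilyl)oxy]undecyl}-1,3-dioxolan-2-yl)pent-3-en-2-one
Conditions: CH2Cl2, 40 °C
Reagents that add atoms: none
Why: Wittig olefination with a stabilised acyl ylide should give the E-enone selectively under neutral conditions that spare the β-ketal aldehyde, forming the future C-5–C-6 bond.

Step 6
Reactants: 10 (E)-5-(2-{11-[(tert-butyldimethylsilyl)oxy]undecyl}-1,3-dioxolan-2-yl)pent-3-en-2-one; 11 dimethyl malonate
Product: 13 methyl trans-2-hydroxy-4-oxo-6-[(2-{11-[(tert-butyldimethylsilyl)oxy]undecyl}-1,3-dioxolan-2-yl)methyl]cyclohex-2-ene-1-carboxylate (racemic), via Michael adduct 12 (not isolated)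
Conditions: NaOMe (0.1 equiv), MeOH, 0 °C to rt; then NaOMe (1.3 equiv), MeOH, reflux; cold 1 M HCl to pH 4
Reagents that add atoms: none
Why: Catalytic methoxide generates the malonate anion, which adds in a 1,4 sense to the enone β-carbon (future C-6) and forms the C-1–C-6 bond; once the remaining methoxide is added, the methyl-ketone enolate (future C-3) attacks one malonate ester in a Dieckmann step that forms the C-2–C-3 bond, and deprotonation of the resulting vinylogous acid drains all preceding equilibria. The closest known reaction type is the Michael–Dieckmann synthesis of 6-alkyl dihydroresorcylates from alk-3-en-2-ones and malonic esters. The ring closes in a 6-(enolendo)-exo-trig mode. C-6 forms without facial bias (racemate), and C-1, which stays epimerisable between the ester and the enolised ketone, should settle trans to the C-6 side chain under thermodynamic control; both centres disappear in step 7. The step needs conjugate instead of carbonyl addition and closure from the methyl instead of the methylene side: the stabilised malonate anion secures the first, and the second follows because attack from C-5 could only give a four-membered ring. Keeping the base catalytic while enone is still present should let malonate addition outpace deprotonation of the γ-methylene next to the ketal, whose dienolate could otherwise deconjugate or expel a ketal oxygen.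

Step 7
Reactants: 13 methyl trans-2-hydroxy-4-oxo-6-[(2-{11-[(tert-butyldimethylsilyl)oxy]undecyl}-1,3-dioxolan-2-yl)methyl]cyclohex-2-ene-1-carboxylate
Product: 14 methyl 3,5-dibromo-2,4-dihydroxy-6-[(2-{11-[(tert-butyldimethylsilyl)oxy]undecyl}-1,3-dioxolan-2-yl)methyl]benzoate
Conditions: Br2 (3.05 equiv), NaOAc (6 equiv), AcOH, 15 °C to rt; aq. Na2S2O3
Reagents that add atoms: bromine, BrBr
Why: Halogenative dehydrogenation of a dihydroresorcylate, in which the enol is brominated twice at C-3, the dienol of the 3,3-dibromide loses HBr in a 1,4 sense to aromatise and the third equivalent brominates C-5, while acetate captures each equivalent of HBr so that the dioxolane and silyl ether never meet strong acid.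

Step 8
Reactants: 14 methyl 3,5-dibromo-2,4-dihydroxy-6-[(2-{11-[(tert-butyldimethylsilyl)oxy]undecyl}-1,3-dioxolan-2-yl)methyl]benzoate
Product: 15 methyl 2,4-dihydroxy-6-[(2-{11-[(tert-butyldimethylsilyl)oxy]undecyl}-1,3-dioxolan-2-yl)methyl]benzoate
Conditions: H2 (1 atm), 10% Pd/C, Et3N (3 equiv), EtOAc, rt
Reagents that add atoms: none
Why: Palladium-catalysed hydrogenolysis of aryl C–Br bonds (hydrodehalogenation) with an amine as HBr scavenger should remove both bromines without touching the ester, ketal or silyl ether.

Step 9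
Reactants: 15 methyl 2,4-dihydroxy-6-[(2-{11-[(tert-butyldimethylsilyl)oxy]undecyl}-1,3-dioxolan-2-yl)methyl]benzoate
Product: 16 methyl 2-hydroxy-4-methoxy-6-[(2-{11-[(tert-butyldimethylsilyl)oxy]undecyl}-1,3-dioxolan-2-yl)methyl]benzoate
Conditions: MeI (1.1 equiv), K2CO3 (1.2 equiv), acetone, rt
Reagents that add atoms: iodomethane, CI
Why: Williamson O-methylation under mild carbonate conditions should take only the C-4 phenol, because the C-2 hydroxyl is hydrogen-bonded to the ester carbonyl and is far less acidic and nucleophilic.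

Step 10
Reactants: 16 methyl 2-hydroxy-4-methoxy-6-[(2-{11-[(tert-butyldimethylsilyl)oxy]undecyl}-1,3-dioxolan-2-yl)methyl]benzoate
Product: 17 2-hydroxy-4-methoxy-6-[(2-{11-[(tert-butyldimethylsilyl)oxy]undecyl}-1,3-dioxolan-2-yl)methyl]benzoic acid
Conditions: KOH (10 equiv), EtOH/H2O (4:1), 80 °C; cold 1 M HCl to pH 4
Reagents that add atoms: potassium hydroxide, [K+].[OH-]
Why: Saponification of the hindered, hydrogen-bonded salicylate needs hot concentrated hydroxide, which the ketal tolerates, and keeping the ketone masked prevents Claisen-type closure of a side-chain enolate onto the ester.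

Step 11
Reactants: 17 2-hydroxy-4-methoxy-6-[(2-{11-[(tert-butyldimethylsilyl)oxy]undecyl}-1,3-dioxolan-2-yl)methyl]benzoic acid
Product: 18 2-hydroxy-6-(13-hydroxy-2-oxotridecyl)-4-methoxybenzoic acid (CNP0165592.0)
Conditions: 1 M HCl/THF (1:3), rt
Reagents that add atoms: water, O
Why: Acid-catalysed hydrolysis cleaves the dioxolane and the primary silyl ether in one operation, and room temperature in an aqueous medium should avoid decarboxylation of the β-resorcylic acid and cyclodehydration of the keto acid to an isocoumarin.

**Compound list**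

1 | 12-hydroxydodecanoic acid | OCCCCCCCCCCCC(=O)O | starting material
2 | tert-butyldimethylsilyl 12-[(tert-butyldimethylsilyl)oxy]dodecanoate (not isolated) | CC(C)(C)[Si](C)(C)OCCCCCCCCCCCC(=O)O[Si](C)(C)C(C)(C)C | intermediate
3 | 12-[(tert-butyldimethylsilyl)oxy]dodecanoic acid | CC(C)(C)[Si](C)(C)OCCCCCCCCCCCC(=O)O | intermediate
4 | Meldrum's acid (2,2-dimethyl-1,3-dioxane-4,6-dione) | CC1(C)OC(=O)CC(=O)O1 | starting material
5 | 5-{12-[(tert-butyldimethylsilyl)oxy]-1-hydroxydodecylidene}-2,2-dimethyl-1,3-dioxane-4,6-dione (acyl Meldrum's acid, enol form; not isolated) | CC1(C)OC(=O)C(=C(O)CCCCCCCCCCCO[Si](C)(C)C(C)(C)C)C(=O)O1 | intermediate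
6 | methyl 14-[(tert-butyldimethylsilyl)oxy]-3-oxotetradecanoate | COC(=O)CC(=O)CCCCCCCCCCCO[Si](C)(C)C(C)(C)C | intermediate
7 | methyl 2-(2-{11-[(tert-butyldimethylsilyl)oxy]undecyl}-1,3-dioxolan-2-yl)acetate | COC(=O)CC1(CCCCCCCCCCCO[Si](C)(C)C(C)(C)C)OCCO1 | intermediate
8 | 2-(2-{11-[(tert-butyldimethylsilyl)oxy]undecyl}-1,3-dioxolan-2-yl)acetaldehyde | O=CCC1(CCCCCCCCCCCO[Si](C)(C)C(C)(C)C)OCCO1 | intermediate
9 | 1-(triphenylphosphoranylidene)propan-2-one | CC(=O)C=P(c1ccccc1)(c1ccccc1)c1ccccc1 | starting material
10 | (E)-5-(2-{11-[(tert-butyldimethylsilyl)oxy]undecyl}-1,3-dioxolan-2-yl)pent-3-en-2-one | CC(=O)/C=C/CC1(CCCCCCCCCCCO[Si](C)(C)C(C)(C)C)OCCO1 | intermediate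
11 | dimethyl malonate | COC(=O)CC(=O)OC | starting material
12 | dimethyl 2-[1-(2-{11-[(tert-butyldimethylsilyl)oxy]undecyl}-1,3-dioxolan-2-yl)-4-oxopentan-2-yl]malonate (racemic Michael adduct; not isolated) | COC(=O)C(C(=O)OC)C(CC(C)=O)CC1(CCCCCCCCCCCO[Si](C)(C)C(C)(C)C)OCCO1 | intermediate
13 | methyl trans-2-hydroxy-4-oxo-6-[(2-{11-[(tert-butyldimethylsilyl)oxy]undecyl}-1,3-dioxolan-2-yl)methyl]cyclohex-2-ene-1-carboxylate (racemic; ester and side chain on opposite faces; one enantiomer drawn) | COC(=O)[C@@H]1C(O)=CC(=O)C[C@H]1CC2(CCCCCCCCCCCO[Si](C)(C)C(C)(C)C)OCCO2 | intermediate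
14 | methyl 3,5-dibromo-2,4-dihydroxy-6-[(2-{11-[(tert-butyldimethylsilyl)oxy]undecyl}-1,3-dioxolan-2-yl)methyl]benzoate | COC(=O)c1c(O)c(Br)c(O)c(Br)c1CC2(CCCCCCCCCCCO[Si](C)(C)C(C)(C)C)OCCO2 | intermediate
15 | methyl 2,4-dihydroxy-6-[(2-{11-[(tert-butyldimethylsilyl)oxy]undecyl}-1,3-dioxolan-2-yl)methyl]benzoate | COC(=O)c1c(O)cc(O)cc1CC2(CCCCCCCCCCCO[Si](C)(C)C(C)(C)C)OCCO2 | intermediate
16 | methyl 2-hydroxy-4-methoxy-6-[(2-{11-[(tert-butyldimethylsilyl)oxy]undecyl}-1,3-dioxolan-2-yl)methyl]benzoate | COC(=O)c1c(O)cc(OC)cc1CC2(CCCCCCCCCCCO[Si](C)(C)C(C)(C)C)OCCO2 | intermediate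
17 | 2-hydroxy-4-methoxy-6-[(2-{11-[(tert-butyldimethylsilyl)oxy]undecyl}-1,3-dioxolan-2-yl)methyl]benzoic acid | OC(=O)c1c(O)cc(OC)cc1CC2(CCCCCCCCCCCO[Si](C)(C)C(C)(C)C)OCCO2 | intermediate
18 | 2-hydroxy-6-(13-hydroxy-2-oxotridecyl)-4-methoxybenzoic acid (CNP0165592.0; achiral) | COc1cc(O)c(C(=O)O)c(CC(=O)CCCCCCCCCCCO)c1 | target

**Step count and risks**

Total step count: 11. Longest linear sequence: 11 steps (1 to 18); all other inputs are commercial.

Steps most likely to fail, riskiest first:

Step 7. The HBr released during bromination may not be buffered fast enough, so that the dioxolane opens to an enol ether that is then brominated, or the silyl ether is lost; the sequence could also stall before the 1,4-elimination. The fallback sets out from 13 and returns at 16, so steps 8 and 9 are no longer needed. O-Methylation of the vinylogous acid (Me2SO4, K2CO3, acetone, rt) should favour the oxygen remote from the cation-chelating β-keto ester and give methyl trans-4-methoxy-2-oxo-6-[(2-{11-[(tert-butyldimethylsilyl)oxy]undecyl}-1,3-dioxolan-2-yl)methyl]cyclohex-3-ene-1-carboxylate F1; any 2-methoxy isomer is removed by chromatography. Deprotonation at C-1 with NaH and trapping with PhSeCl (THF, 0 °C) should give methyl 4-methoxy-2-oxo-1-(phenylselanyl)-6-[(2-{11-[(tert-butyldimethylsilyl)oxy]undecyl}-1,3-dioxolan-2-yl)methyl]cyclohex-3-ene-1-carboxylate F2, with selenium entering anti to the side chain and therefore syn to the C-6 hydrogen. Oxidation with H2O2/pyridine (CH2Cl2, 0 °C to rt) triggers selenoxide syn-elimination across C-1–C-6, and the dienone tautomerises to 16. Every stage is basic or neutral.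

Step 6. Base may consume the enone before malonate adds, through deprotonation of the γ-methylene between alkene and ketal (deconjugation or vinylogous expulsion of a ketal oxygen) or through retro-Michael reversal during the slow Dieckmann stage. The fallback sets out from 8 and 11 and returns at 12. Knoevenagel condensation (piperidine/AcOH cat., CH2Cl2, 4 Å molecular sieves, rt) gives dimethyl 2-[2-(2-{11-[(tert-butyldimethylsilyl)oxy]undecyl}-1,3-dioxolan-2-yl)ethylidene]malonate F3. Conjugate addition of the lithium enolate of acetone (acetone, LiN(iPr)2, THF, −78 °C) then gives 12 as an isolated compound, and NaOMe (1.3 equiv) in MeOH at reflux, as in the second stage of step 6, closes it to 13. The same ring bonds result, but no enone is ever exposed to alkoxide; C-1–C-6 comes from the condensation and C-5–C-6 from the enolate addition.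

Step 4. The aluminium hemiacetal may break down before the quench and be over-reduced to the alcohol, and the β,β-dialkoxy aldehyde may lose a ketal oxygen by β-elimination during purification. The fallback sets out from 7 and returns at 8. Full reduction (LiAlH4, THF, 0 °C) gives 2-(2-{11-[(tert-butyldimethylsilyl)oxy]undecyl}-1,3-dioxolan-2-yl)ethan-1-ol F4, and Parikh–Doering oxidation (SO3·pyridine, DMSO, iPr2NEt, CH2Cl2, 0 °C) returns 8, which goes into step 5 without chromatography.

**Further compounds**

F1 | step 7 | methyl trans-4-methoxy-2-oxo-6-[(2-{11-[(tert-butyldimethylsilyl)oxy]undecyl}-1,3-dioxolan-2-yl)methyl]cyclohex-3-ene-1-carboxylate (racemic; one enantiomer drawn) | COC(=O)[C@@H]1C(=O)C=C(OC)C[C@H]1CC2(CCCCCCCCCCCO[Si](C)(C)C(C)(C)C)OCCO2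
F2 | step 7 | methyl 4-methoxy-2-oxo-1-(phenylselanyl)-6-[(2-{11-[(tert-butyldimethylsilyl)oxy]undecyl}-1,3-dioxolan-2-yl)methyl]cyclohex-3-ene-1-carboxylate (racemic; selenium trans to the side chain; one enantiomer drawn) | COC(=O)[C@@]1([Se]c3ccccc3)C(=O)C=C(OC)C[C@H]1CC2(CCCCCCCCCCCO[Si](C)(C)C(C)(C)C)OCCO2
F3 | step 6 | dimethyl 2-[2-(2-{11-[(tert-butyldimethylsilyl)oxy]undecyl}-1,3-dioxolan-2-yl)ethylidene]malonate | COC(=O)C(C(=O)OC)=CCC1(CCCCCCCCCCCO[Si](C)(C)C(C)(C)C)OCCO1
F4 | step 4 | 2-(2-{11-[(tert-butyldimethylsilyl)oxy]undecyl}-1,3-dioxolan-2-yl)ethan-1-ol | OCCC1(CCCCCCCCCCCO[Si](C)(C)C(C)(C)C)OCCO1
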